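**Retrosynthetic overview**

1. 40 ⇐ 39 (desilylation) ⇐ 38 (diimide) ⇐ 37: the nine-membered azacycle is closed last by RCM (C3=C4) across the δ-lactam.
2. 37 ⇐ core aldehyde 25 + amine 35 (Evans syn-aldol, sets C2/C18) by reductive amination/lactamisation (N–C7, N–C1).
3. 25 ⇐ 16: cycloheptene by a first RCM (C6=C12); C5 made quaternary by aldehyde hydroxymethylation; C14 set by Krapcho protonation.
4. 16 ⇐ ester 13 by Ireland–Claisen rearrangement (C5–C8 bond, C8 quaternary centre, C9=C10 alkene); 13 = alcohol 7 + itaconate-derived acid 12.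
5. 7 ⇐ cyclopentenone by asymmetric Michael addition (C15), pyruvate alkylation, aldol condensation and allylation; ring order B → A → seven-membered carbocycle → δ-lactam → nine-membered ring.

Locants follow yuzurimine-type numbering: N; C1 lactam C=O; C2 CHOH; C3; C4; C5 (quaternary, bears C21H2OAc); C6; C7 (NCH2); C8 (quaternary); C9=C10; C11; C12; C13; C14 (CHCO2Me, C22); C15; C16; C17; C18 (CHMe, C20); C19 (NCH2). Assumption: 14–21 are carried as C5-epimer mixtures (C5 is rebuilt in step 15), so C5 is left undefined in their SMILES.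

**Route**

Step 1
Reactants: 1 cyclopent-2-en-1-one; 2 dimethyl malonate
Product: 3 dimethyl 2-[(1S)-3-oxocyclopentyl]propanedioate
Conditions: (S)-ALB [AlLi-bis((S)-binaphthoxide)] 5 mol %, KOt-Bu 4.5 mol %, 4 Å MS, THF, rt
Reagents that add atoms: none
Why: Catalytic asymmetric Michael addition (Shibasaki heterobimetallic catalysis); the (S)-BINOL catalyst, antipode of the (R)-catalyst that gives the (R)-adduct, sets C15 as S in high ee.

Step 2
Reactants: 3 Michael adduct; 4 methyl 3-bromo-2-oxopropanoate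
Product: 5 dimethyl 2-(3-methoxy-2,3-dioxopropyl)-2-[(1S)-3-oxocyclopentyl]propanedioate
Conditions: NaH (1.05 equiv), THF, 0 °C; then 4, 0 °C → rt
Reagents that add atoms: none
Why: Malonate C-alkylation (SN2); NaH removes only the malonate C–H and the α-bromo ketone is a very reactive electrophile, giving quaternary C14 and the C13–C8(=O)–C1 chain.

Step 3
Reactants: 5 keto triester
Product: 6 trimethyl (3aS)-6-oxo-2,3,3a,4,5,6-hexahydropentalene-1,3,3-tricarboxylate
Conditions: p-TsOH·H2O (10 mol %), PhMe, reflux, Dean–Stark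
Reagents that add atoms: none
Why: Intramolecular aldol condensation (5-exo); the cyclopentanone enol carbon C9 attacks the highly electrophilic α-keto ester carbonyl C8 and dehydration gives the doubly conjugated C8=C9 alkene, while the alternative bridged aldols cannot dehydrate and revert.

Step 4
Reactants: 6 bicyclic enone
Product: 7 trimethyl (3aS,6S)-6-hydroxy-6-(prop-2-en-1-yl)-2,3,3a,4,5,6-hexahydropentalene-1,3,3-tricarboxylate
Conditions: allylMgBr, CeCl3, THF, −78 °C; sat. aq. NH4Cl at −78 °C
Reagents that add atoms: allylmagnesium bromide, C=CC[Mg]Br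
Why: Organocerium 1,2-addition to the ketone (conjugate addition suppressed, esters inert at −78 °C) from the convex face of the folded bicycle, so allyl is cis to H-15 and the C10–O bond lies on the concave face.

Step 5
Reactants: 8 itaconic anhydride
Product: 9 4-[(4-methoxyphenyl)methoxy]-2-methylidene-4-oxobutanoic acid
Conditions: 4-methoxybenzyl alcohol, PhMe, 70 °C
Reagents that add atoms: 4-methoxybenzyl alcohol, COc1ccc(CO)cc1
Why: Regioselective anhydride alcoholysis; the alcohol opens the non-conjugated, less hindered carbonyl and leaves the acrylic acid free.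

Step 6
Reactants: 9 PMB half-ester
Product: 11 4-methoxybenzyl 3-[methoxy(methyl)carbamoyl]but-3-enoate, via acyl imidazolide 10 (not isolated)
Conditions: CDI, CH2Cl2, 0 °C → rt; then MeNH(OMe)·HCl, rt
Reagents that add atoms: N,O-dimethylhydroxylamine hydrochloride, CNOC.Cl
Why: Amide coupling through the acyl imidazolide (Weinreb amide formation); the PMB ester is inert.

Step 7
Reactants: 11 PMB ester Weinreb amide
Product: 12 3-[methoxy(methyl)carbamoyl]but-3-enoic acid
Conditions: TFA, anisole, CH2Cl2, 0 °C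
Reagents that add atoms: none
Why: Acidolysis (SN1) of the PMB ester with anisole as cation trap frees the acid without touching the Weinreb acrylamide.

Step 8
Reactants: 7 tertiary allylic alcohol; 12 acid
Product: 13 C10 ester of 7 with acid 12
Conditions: DCC, DMAP (1 equiv), CH2Cl2, 0 °C → rt
Reagents that add atoms: none
Why: Steglich esterification; DMAP acyl transfer (acylpyridinium/ketene from the activated CH2 acid) acylates even the tertiary alcohol under non-basic conditions, so lactonisation onto the C1 ester is avoided.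

Step 9
Reactants: 13 allylic ester
Product: 16 Claisen acid (C8 quaternary; C9=C10 alkene), via silyl ketene acetal 14 (not isolated), via trimethylsilyl ester 15 (not isolated)
Conditions: LiHMDS (1.2 equiv), TMSCl/Et3N, THF, −78 °C → rt, then 50 °C; 1 M HCl
Reagents that add atoms: none
Why: Ireland–Claisen rearrangement; the [3,3]-shift is suprafacial on the O–C10–C9=C8 unit, so C5 is delivered to C8 on the face that carried the C10–O bond (trans to H-15), which sets the C8 quaternary centre and creates the tetrasubstituted C9=C10 alkene (the TMS group of 14 and 15 comes from TMSCl and is lost on work-up).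

Step 10
Reactants: 16 Claisen acid
Product: 17 cycloheptadiene acid (5-5-7 tricycle; C6=C12)
Conditions: Grubbs II (5 mol %), CH2Cl2 (5 mM), 40 °C
Reagents that add atoms: none
Why: Ring-closing metathesis of the allyl terminal alkene onto the 1,1-disubstituted acrylamide, helped by the cis arrangement of the two arms on C9=C10 and the quaternary C8; the tetrasubstituted alkene is inert.

Step 11
Reactants: 17 cycloheptadiene acid
Product: 18 C6,C12-dihydro acid
Conditions: H2 (1 atm), 10 % Pd/C, EtOAc, rt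
Reagents that add atoms: none
Why: Chemoselective heterogeneous hydrogenation of the trisubstituted enamide alkene (tetrasubstituted C9=C10 is not reduced); H2 adds from the face opposite the C1 ester, placing the C7 carboxamide cis to C1 at C6.

Step 12
Reactants: 18 gem-diester acid
Product: 19 C14 mono-ester acid
Conditions: LiCl, H2O, DMSO, 140 °C
Reagents that add atoms: none
Why: Krapcho demethoxycarbonylation, specific for the geminal diester; the ester enol is protonated from the convex face (cis to H-15, away from the C5 branch on C8), giving CO2Me cis to C16, and the free acid buffers the medium so this kinetic product is not epimerised.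

Step 13
Reactants: 19 acid
Product: 20 S-ethyl thioester
Conditions: EtSH, DCC, DMAP (cat.), CH2Cl2, 0 °C → rt
Reagents that add atoms: ethanethiol, CCS
Why: Steglich thioesterification of the only free acid; a thioester is chosen over an acid chloride to avoid participation of the neighbouring Weinreb amide.

Step 14
Reactants: 20 thioester
Product: 21 C4 aldehyde
Conditions: Et3SiH, 10 % Pd/C, acetone, rt
Reagents that add atoms: none
Why: Fukuyama reduction; the thioester is reduced to the aldehyde while esters, the Weinreb amide and the tetrasubstituted alkene are untouched.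

Step 15
Reactants: 21 C4 aldehyde
Product: 23 C21 acetoxy aldehyde (C5 quaternary), via hydroxy aldehyde 22 (not isolated)
Conditions: (CH2O)n, DBU (0.2 equiv), THF, rt; then Ac2O, pyridine, DMAP (cat.), 0 °C → rt
Reagents that add atoms: formaldehyde (from paraformaldehyde), C=O; acetic anhydride, CC(=O)OC(C)=O
Why: Crossed aldol with formaldehyde (α-hydroxymethylation of the only enolisable aldehyde) then O-acetylation; formaldehyde attacks the C5 enol from the face opposite the C1 ester and the C7 amide, so C21 is anti and the formyl carbon C4 syn to them, which sets the C5 quaternary stereocentre.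

Step 16
Reactants: 23 acetoxy aldehyde
Product: 24 C5-vinyl compound
Conditions: Ph3PCH3Br, KHMDS, THF, 0 °C; then 23, −78 → 0 °C
Reagents that add atoms: methyltriphenylphosphonium bromide, C[P+](c1ccccc1)(c1ccccc1)c1ccccc1.[Br-]
Why: Wittig methylenation of the non-enolisable neopentyl aldehyde; the unstabilised ylide does not attack esters, the acetate or the Weinreb amide at or below 0 °C.

Step 17
Reactants: 24 Weinreb amide
Product: 25 C7 aldehyde
Conditions: DIBAL-H (1.1 equiv), THF, −78 °C; Rochelle salt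
Reagents that add atoms: none
Why: Weinreb amide reduction; the chelated tetrahedral intermediate releases the aldehyde only on work-up, and in THF at −78 °C the methyl esters and the acetate react much more slowly.

Step 18
Reactants: 26 (4S)-4-benzyl-1,3-oxazolidin-2-one
Product: 27 (4S)-4-benzyl-3-propanoyl-1,3-oxazolidin-2-one
Conditions: n-BuLi, THF, −78 °C; EtCOCl, −78 → 0 °C
Reagents that add atoms: propanoyl chloride, CCC(=O)Cl
Why: N-Acylation of the lithiated oxazolidinone (loading of the Evans auxiliary).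

Step 19
Reactants: 27 N-propanoyl oxazolidinone; 28 acrolein
Product: 30 (4S)-4-benzyl-3-[(2S,3R)-3-hydroxy-2-methylpent-4-enoyl]-1,3-oxazolidin-2-one, via boron enolate 29 (not isolated)
Conditions: Bu2BOTf, Et3N, CH2Cl2, −78 → 0 °C; 28, −78 → 0 °C; pH 7 buffer/MeOH
Reagents that add atoms: none
Why: Evans syn-aldol reaction; the (Z)-boron enolate reacts through a Zimmerman–Traxler chair with the benzyl group shielding one face, giving the (2S,3R) syn adduct that becomes C18 and C2.

Step 20
Reactants: 30 aldol adduct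
Product: 31 TBS ether of 30
Conditions: TBSOTf, 2,6-lutidine, CH2Cl2, 0 °C
Reagents that add atoms: tert-butyldimethylsilyl trifluoromethanesulfonate, CC(C)(C)[Si](C)(C)OS(=O)(=O)C(F)(F)F
Why: Silyl ether formation protects the C2 hydroxyl under conditions that do not cause retro-aldol.

Step 21
Reactants: 31 silylated imide
Product: 32 (2R,3R)-3-{[tert-butyl(dimethyl)silyl]oxy}-2-methylpent-4-en-1-ol
Conditions: LiBH4, MeOH (1 equiv), THF, 0 °C
Reagents that add atoms: none
Why: Reductive cleavage of the N-acyl oxazolidinone gives the primary alcohol and returns the auxiliary without epimerising the α-centre.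

Step 22
Reactants: 32 alcohol
Product: 33 (2R,3R)-3-{[tert-butyl(dimethyl)silyl]oxy}-2-methylpent-4-en-1-yl methanesulfonate
Conditions: MsCl, Et3N, CH2Cl2, 0 °C
Reagents that add atoms: methanesulfonyl chloride, CS(=O)(=O)Cl
Why: Sulfonylation of the primary alcohol (mesylate formation).

Step 23
Reactants: 33 mesylate
Product: 34 tert-butyl{[(3R,4R)-5-azido-4-methylpent-1-en-3-yl]oxy}dimethylsilane
Conditions: NaN3, DMF, 50 °C
Reagents that add atoms: sodium azide, [Na+].[N-]=[N+]=[N-]
Why: SN2 displacement of the primary mesylate by azide at moderate temperature, which avoids intramolecular azide–alkene cycloaddition.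

Step 24
Reactants: 34 azide
Product: 35 (2R,3R)-3-{[tert-butyl(dimethyl)silyl]oxy}-2-methylpent-4-en-1-amine
Conditions: PPh3, THF/H2O, 50 °C
Reagents that add atoms: none
Why: Staudinger reduction (iminophosphorane hydrolysis) gives the primary amine without touching the alkene or the silyl ether.

Step 25
Reactants: 25 C7 aldehyde; 35 amine
Product: 37 N-alkyl δ-lactam diene, via secondary amine 36 (not isolated)
Conditions: NaBH(OAc)3, AcOH, ClCH2CH2Cl, rt; then Et3N, PhMe, 110 °C
Reagents that add atoms: none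
Why: Reductive amination followed by intramolecular ester aminolysis (lactamisation); the amine is held next to the C1 ester by the C5/C8 quaternary centres (Thorpe–Ingold) and only the C6 epimer with C7 cis to C1 can close the δ-lactam.

Step 26
Reactants: 37 lactam diene
Product: 38 bridged (Z)-C3=C4 ene-lactam
Conditions: Hoveyda–Grubbs II (15 mol %, portionwise), PhMe (1 mM), 90 °C
Reagents that add atoms: none
Why: Ring-closing metathesis; the N-side-chain terminal alkene and the C5 vinyl group (C4 syn to the lactam bridge) close the nine-membered ring with loss of ethene under high dilution, and the tetrasubstituted C9=C10 alkene is inert.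

Step 27
Reactants: 38 ene-lactam
Product: 39 C2 O-TBS ether of the target
Conditions: 2-nitrobenzenesulfonylhydrazide, Et3N, CH2Cl2, rt
Reagents that add atoms: none
Why: Diimide reduction (concerted syn H2 transfer) saturates the disubstituted C3=C4 alkene and leaves the tetrasubstituted alkene, ester, acetate and lactam untouched.

Step 28
Reactants: 39 silyl ether
Product: 40 CNP0296366.1
Conditions: HF·pyridine, pyridine/THF, 0 °C → rt
Reagents that add atoms: none
Why: Fluoride-mediated desilylation with buffered HF·pyridine frees the C2 hydroxyl while the acetate, methyl ester and lactam survive.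

**Compound list**

1 | cyclopent-2-en-1-one | O=C1C=CCC1 | starting material
2 | dimethyl malonate | COC(=O)CC(=O)OC | starting material
3 | dimethyl 2-[(1S)-3-oxocyclopentyl]propanedioate | O=C1C[C@@H](C(C(=O)OC)C(=O)OC)CC1 | intermediate
4 | methyl 3-bromo-2-oxopropanoate (methyl bromopyruvate) | COC(=O)C(=O)CBr | starting material
5 | dimethyl 2-(3-methoxy-2,3-dioxopropyl)-2-[(1S)-3-oxocyclopentyl]propanedioate | O=C1C[C@@H](C(CC(=O)C(=O)OC)(C(=O)OC)C(=O)OC)CC1 | intermediate
6 | trimethyl (3aS)-6-oxo-2,3,3a,4,5,6-hexahydropentalene-1,3,3-tricarboxylate (C8=C9 enone) | COC(=O)C1=C2C(=O)CC[C@@H]2C(C(=O)OC)(C(=O)OC)C1 | intermediate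
7 | trimethyl (3aS,6S)-6-hydroxy-6-(prop-2-en-1-yl)-2,3,3a,4,5,6-hexahydropentalene-1,3,3-tricarboxylate (allyl cis to H-15) | COC(=O)C1=C2[C@@](O)(CC=C)CC[C@@H]2C(C(=O)OC)(C(=O)OC)C1 | intermediate
8 | itaconic anhydride (3-methylideneoxolane-2,5-dione) | C=C1CC(=O)OC1=O | starting material
9 | 4-[(4-methoxyphenyl)methoxy]-2-methylidene-4-oxobutanoic acid | C=C(CC(=O)OCc1ccc(OC)cc1)C(=O)O | intermediate
10 | 4-methoxybenzyl 3-(imidazole-1-carbonyl)but-3-enoate | C=C(CC(=O)OCc1ccc(OC)cc1)C(=O)n1ccnc1 | intermediate (not isolated)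
11 | 4-methoxybenzyl 3-[methoxy(methyl)carbamoyl]but-3-enoate | C=C(CC(=O)OCc1ccc(OC)cc1)C(=O)N(C)OC | intermediate
12 | 3-[methoxy(methyl)carbamoyl]but-3-enoic acid | C=C(CC(=O)O)C(=O)N(C)OC | intermediate
13 | trimethyl (3aS,6S)-6-({3-[methoxy(methyl)carbamoyl]but-3-enoyl}oxy)-6-(prop-2-en-1-yl)-2,3,3a,4,5,6-hexahydropentalene-1,3,3-tricarboxylate | COC(=O)C1=C2[C@@](OC(=O)CC(=C)C(=O)N(C)OC)(CC=C)CC[C@@H]2C(C(=O)OC)(C(=O)OC)C1 | intermediate
14 | trimethylsilyl ketene acetal of 13 (C4(OTMS)=C5H, geometry not assigned) | COC(=O)C1=C2[C@@](OC(O[Si](C)(C)C)=CC(=C)C(=O)N(C)OC)(CC=C)CC[C@@H]2C(C(=O)OC)(C(=O)OC)C1 | intermediate (not isolated)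
15 | trimethylsilyl ester of 16 | COC(=O)C1(C(=O)OC)C[C@](C(=O)OC)(C(C(=O)O[Si](C)(C)C)C(=C)C(=O)N(C)OC)C2=C(CC=C)CC[C@H]12 | intermediate (not isolated)
16 | Claisen acid: hexahydropentalene with quaternary C8 (C1O2Me; branch C5H(CO2H)–C6(=CH2)–C7(O)N(OMe)Me trans to H-15), C9=C10 alkene, allyl on C10, gem-diester at C14 | COC(=O)C1(C(=O)OC)C[C@](C(=O)OC)(C(C(=O)O)C(=C)C(=O)N(C)OC)C2=C(CC=C)CC[C@H]12 | intermediate
17 | 5-5-7 tricyclic diene acid (C6=C12 and C9=C10; CO2H on C5; Weinreb amide C7 on C6; C1O2Me on C8; gem-diester at C14) | COC(=O)C1(C(=O)OC)C[C@]2(C(=O)OC)C(C(=O)O)C(C(=O)N(C)OC)=CCC3=C2[C@@H]1CC3 | intermediate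
18 | 6,12-dihydro derivative of 17 (C7 amide cis to the C1 ester) | COC(=O)C1(C(=O)OC)C[C@]2(C(=O)OC)C(C(=O)O)[C@@H](C(=O)N(C)OC)CCC3=C2[C@@H]1CC3 | intermediate
19 | C14 mono-ester acid (CO2Me cis to C16, H-14 cis to H-15) | COC(=O)[C@@H]1C[C@]2(C(=O)OC)C(C(=O)O)[C@@H](C(=O)N(C)OC)CCC3=C2[C@@H]1CC3 | intermediate
20 | S-ethyl thioester of 19 | COC(=O)[C@@H]1C[C@]2(C(=O)OC)C(C(=O)SCC)[C@@H](C(=O)N(C)OC)CCC3=C2[C@@H]1CC3 | intermediate
21 | C4 aldehyde (CHO on C5) | COC(=O)[C@@H]1C[C@]2(C(=O)OC)C(C=O)[C@@H](C(=O)N(C)OC)CCC3=C2[C@@H]1CC3 | intermediate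
22 | C5-quaternary hydroxy aldehyde (C21H2OH anti, C4HO syn to C1 ester and C7 amide) | COC(=O)[C@@H]1C[C@]2(C(=O)OC)[C@@](CO)(C=O)[C@@H](C(=O)N(C)OC)CCC3=C2[C@@H]1CC3 | intermediate (not isolated)
23 | C21 acetate of 22 | COC(=O)[C@@H]1C[C@]2(C(=O)OC)[C@@](COC(C)=O)(C=O)[C@@H](C(=O)N(C)OC)CCC3=C2[C@@H]1CC3 | intermediate
24 | C5-vinyl Weinreb amide | COC(=O)[C@@H]1C[C@]2(C(=O)OC)[C@@](COC(C)=O)(C=C)[C@@H](C(=O)N(C)OC)CCC3=C2[C@@H]1CC3 | intermediate
25 | C7 aldehyde (carbocyclic core) | COC(=O)[C@@H]1C[C@]2(C(=O)OC)[C@@](COC(C)=O)(C=C)[C@@H](C=O)CCC3=C2[C@@H]1CC3 | intermediate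
26 | (4S)-4-benzyl-1,3-oxazolidin-2-one | O=C1N[C@@H](Cc2ccccc2)CO1 | starting material
27 | (4S)-4-benzyl-3-propanoyl-1,3-oxazolidin-2-one | CCC(=O)N1[C@@H](Cc2ccccc2)COC1=O | intermediate
28 | acrolein (prop-2-enal) | C=CC=O | starting material
29 | (Z)-dibutylboron enolate of 27 | CCCCB(CCCC)O/C(=C\C)N1[C@@H](Cc2ccccc2)COC1=O | intermediate (not isolated)
30 | (4S)-4-benzyl-3-[(2S,3R)-3-hydroxy-2-methylpent-4-enoyl]-1,3-oxazolidin-2-one | C=C[C@@H](O)[C@H](C)C(=O)N1[C@@H](Cc2ccccc2)COC1=O | intermediate
31 | (4S)-4-benzyl-3-[(2S,3R)-3-{[tert-butyl(dimethyl)silyl]oxy}-2-methylpent-4-enoyl]-1,3-oxazolidin-2-one | C=C[C@@H](O[Si](C)(C)C(C)(C)C)[C@H](C)C(=O)N1[C@@H](Cc2ccccc2)COC1=O | intermediate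
32 | (2R,3R)-3-{[tert-butyl(dimethyl)silyl]oxy}-2-methylpent-4-en-1-ol | C=C[C@@H](O[Si](C)(C)C(C)(C)C)[C@H](C)CO | intermediate
33 | (2R,3R)-3-{[tert-butyl(dimethyl)silyl]oxy}-2-methylpent-4-en-1-yl methanesulfonate | C=C[C@@H](O[Si](C)(C)C(C)(C)C)[C@H](C)COS(C)(=O)=O | intermediate
34 | tert-butyl{[(3R,4R)-5-azido-4-methylpent-1-en-3-yl]oxy}dimethylsilane | C=C[C@@H](O[Si](C)(C)C(C)(C)C)[C@H](C)CN=[N+]=[N-] | intermediate
35 | (2R,3R)-3-{[tert-butyl(dimethyl)silyl]oxy}-2-methylpent-4-en-1-amine | C=C[C@@H](O[Si](C)(C)C(C)(C)C)[C@H](C)CN | intermediate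
36 | secondary amine from 25 and 35 (C7–NH–C19) | COC(=O)[C@@H]1C[C@]2(C(=O)OC)[C@@](COC(C)=O)(C=C)[C@@H](CNC[C@@H](C)[C@H](O[Si](C)(C)C(C)(C)C)C=C)CCC3=C2[C@@H]1CC3 | intermediate (not isolated)
37 | N-alkyl δ-lactam diene (N–C1(=O) lactam; C5 vinyl; N-[(2R,3R)-3-silyloxy-2-methylpent-4-enyl]) | COC(=O)[C@@H]1C[C@@]23C(=O)N(C[C@@H](C)[C@H](O[Si](C)(C)C(C)(C)C)C=C)C[C@@H](CCC4=C2[C@@H]1CC4)[C@]3(COC(C)=O)C=C | intermediate
38 | bridged (Z)-C3=C4 ene-lactam with the nine-membered ring, C2 OTBS | COC(=O)[C@@H]1C[C@@]23C(=O)N4C[C@@H](CCC5=C2[C@@H]1CC5)[C@]3(COC(C)=O)/C=C\[C@@H](O[Si](C)(C)C(C)(C)C)[C@H](C)C4 | intermediate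
39 | C2 O-TBS ether of the target | COC(=O)[C@@H]1C[C@@]23C(=O)N4C[C@@H](CCC5=C2[C@@H]1CC5)[C@]3(COC(C)=O)CC[C@@H](O[Si](C)(C)C(C)(C)C)[C@H](C)C4 | intermediate
40 | CNP0296366.1 | COC(=O)[C@@H]1C[C@@]23C(=O)N4C[C@@H](CCC5=C2[C@@H]1CC5)[C@]3(COC(C)=O)CC[C@@H](O)[C@H](C)C4 | target

**Step count**

Total: 28 steps. Longest linear sequence: 18 steps (1–4, 8–17, 25–28), 64 % of the total. Side branches: steps 5–7 (acid 12) and steps 18–24 (amine 35).

**Steps most likely to fail, with fallbacks**

Step 9 (Ireland–Claisen). The rearrangement must form the quaternary C8 at the ester-bearing end of a tetrasubstituted alkene from a hindered tertiary ester, and γ-deprotonation at C15 or elimination may compete. The fallback inverts the order of the two ring-forming events. Starting from 13, RCM with Grubbs II first gives the seven-membered spiro-lactone F1. Enolisation and silylation of this lactone (LiHMDS, TMSCl) then triggers a lactone-enolate Claisen rearrangement through an enforced boat. This converts the lactone directly into the cycloheptadiene acid 17, where the route is rejoined.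

Step 26 (RCM to the bridged nine-membered ring). The two partners are a neopentyl vinyl group and a hindered allylic silyl ether, and the product is a bridged bicycle. The fallback closes the nine-membered ring before the lactam bridge exists. Starting from 36, isolated by stopping step 25 at room temperature, the amine is converted into its TsOH salt and cyclised by RCM to the unbridged nine-membered cyclic amine F2. Heating this with Et3N in toluene then closes the δ-lactam transannularly and returns 38.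

Step 15 (facial selectivity of the hydroxymethylation at C5). If formaldehyde enters syn to the C1 ester, the two one-carbon groups on C5 can exchange roles. Starting from 21, the aldol is stopped at the epimeric hydroxy aldehyde F3. TBDPSCl/imidazole gives the silyl ether F4, NaBH4 reduces its aldehyde to the alcohol F5, and Ac2O/pyridine gives the acetate F6. HF·pyridine then removes the silyl group to give the alcohol F7, and Dess–Martin oxidation of this alcohol gives 23.

**Further compounds**

F1 | step 9 | spiro seven-membered unsaturated lactone from RCM of 13 (ring C10–O–C4(=O)–C5H2–C6=C12H–C11H2) | COC(=O)C1=C2[C@@]3(CC=C(C(=O)N(C)OC)CC(=O)O3)CC[C@@H]2C(C(=O)OC)(C(=O)OC)C1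
F2 | step 26 | unbridged (Z)-nine-membered cyclic amine (C3=C4 closed, C1 ester still free) | COC(=O)[C@@H]1C[C@]2(C(=O)OC)[C@@](COC(C)=O)(/C=C\[C@@H](O[Si](C)(C)C(C)(C)C)[C@H](C)CNC5)[C@@H]5CCC3=C2[C@@H]1CC3
F3 | step 15 | C5 epimer of 22 (CH2OH syn, CHO anti to C1 ester and C7 amide) | COC(=O)[C@@H]1C[C@]2(C(=O)OC)[C@](CO)(C=O)[C@@H](C(=O)N(C)OC)CCC3=C2[C@@H]1CC3
F4 | step 15 | TBDPS ether of F3 | COC(=O)[C@@H]1C[C@]2(C(=O)OC)[C@](CO[Si](c4ccccc4)(c4ccccc4)C(C)(C)C)(C=O)[C@@H](C(=O)N(C)OC)CCC3=C2[C@@H]1CC3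
F5 | step 15 | primary alcohol from reduction of F4 | COC(=O)[C@@H]1C[C@]2(C(=O)OC)[C@](CO[Si](c4ccccc4)(c4ccccc4)C(C)(C)C)(CO)[C@@H](C(=O)N(C)OC)CCC3=C2[C@@H]1CC3
F6 | step 15 | acetate of F5 | COC(=O)[C@@H]1C[C@]2(C(=O)OC)[C@](CO[Si](c4ccccc4)(c4ccccc4)C(C)(C)C)(COC(C)=O)[C@@H](C(=O)N(C)OC)CCC3=C2[C@@H]1CC3
F7 | step 15 | desilylated alcohol from F6 (CH2OH syn, CH2OAc anti) | COC(=O)[C@@H]1C[C@]2(C(=O)OC)[C@](CO)(COC(C)=O)[C@@H](C(=O)N(C)OC)CCC3=C2[C@@H]1CC3
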